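The ring is numbered C1 (ketone), C2 (bearing C7H2O), C3 (=CH), C4 (O-tiglate), C5 (isopropyl), C6 (OAc). O4 and C1 sit 1,4 to each other across the C2=C3 double bond, so the cyclohexenone is unfolded to a γ-butyrolactone (ring C1–O4–C4–C5–C6) whose C4 side chain is a (Z)-2-bromoallyl unit. Bromine–lithium exchange then forges C1–C2; the lactone oxygen is expelled as the C4 hydroxyl, so carbocycle, enone and free O4 arise at once. The 4,5-cis/5,6-trans pattern equals an all-trans lactone, set on an (R)-butenolide by conjugate addition and enolate hydroxylation. O7 is carried as an acid-labile acetal, O6 as a TBS ether, allowing one double tigloylation.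

Key step: step 10

Assumption: 1 is taken as a catalogue compound (the enantiomer of the commoner S form, otherwise reached from D-glutamic acid); the labels C1–C7, O4, O6 and O7 always mean the target numbering, so lactone positions 2, 3, 4 and 5 are C1, C6, C5 and C4, and the exocyclic carbon of 1 is C3.

Step 1
Reactants: 1 (R)-5-(hydroxymethyl)furan-2(5H)-one
Product: 2 (R)-5-(trityloxymethyl)furan-2(5H)-one
Conditions: TrCl, pyridine, rt
Reagents that add atoms: trityl chloride ClC(c1ccccc1)(c1ccccc1)c1ccccc1
Why: Trityl ether formation takes the primary hydroxyl, and pyridine is too weak a base to enolise the butenolide toward the achiral 2-oxyfuran, so C4 keeps its configuration and gains the bulky shield needed in the next step.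

Step 2
Reactants: 2 (R)-5-(trityloxymethyl)furan-2(5H)-one; 3 isopropylmagnesium chloride
Product: 5 (4S,5R)-4-isopropyl-5-(trityloxymethyl)dihydrofuran-2(3H)-one (4,5-trans), via chloromagnesium enolate 4 (not isolated)
Conditions: 3 (2.4 equiv), CuBr·SMe2 (1.2 equiv), THF/Et2O, −78 → −40 °C; aq NH4Cl
Reagents that add atoms: isopropylmagnesium chloride CC(C)[Mg]Cl
Why: Organocuprate 1,4-addition to the butenolide takes place on the face opposite the CH2OTr group, which sets C5 trans to the C4 side chain by substrate control, and enolate 4 is protonated on work-up.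

Step 3
Reactants: 5 (4S,5R)-4-isopropyl-5-(trityloxymethyl)dihydrofuran-2(3H)-one
Product: 7 (3R,4R,5R)-3-hydroxy-4-isopropyl-5-(trityloxymethyl)dihydrofuran-2(3H)-one (all-trans), via potassium enolate 6 (not isolated)
Conditions: KN(SiMe3)2 (1.2 equiv), THF, −78 °C; 2-(phenylsulfonyl)-3-phenyloxaziridine, −78 °C; AcOH
Reagents that add atoms: 2-(phenylsulfonyl)-3-phenyloxaziridine O=S(=O)(c1ccccc1)N1OC1c1ccccc1
Why: In this Davis enolate hydroxylation the oxaziridine delivers oxygen to the planar enolate 6 on the face away from the neighbouring isopropyl group, which sets C6 trans to C5 and completes the all-trans lactone.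

Step 4
Reactants: 7 (3R,4R,5R)-3-hydroxy-4-isopropyl-5-(trityloxymethyl)dihydrofuran-2(3H)-one
Product: 8 (3R,4S,5R)-3-(tert-butyldimethylsilyloxy)-4-isopropyl-5-(trityloxymethyl)dihydrofuran-2(3H)-one
Conditions: TBSCl, imidazole, DMF, rt
Reagents that add atoms: tert-butyldimethylsilyl chloride CC(C)(C)[Si](C)(C)Cl
Why: Imidazole-promoted silylation masks O6 with a group that withstands acid methanolysis, zerovalent palladium, t-BuLi and acylation and can be taken off last with fluoride.

Step 5
Reactants: 8 (3R,4S,5R)-3-(tert-butyldimethylsilyloxy)-4-isopropyl-5-(trityloxymethyl)dihydrofuran-2(3H)-one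
Product: 9 (3R,4S,5R)-3-(tert-butyldimethylsilyloxy)-5-(hydroxymethyl)-4-isopropyldihydrofuran-2(3H)-one
Conditions: TsOH·H2O (cat.), MeOH/CH2Cl2, 0 °C → rt
Reagents that add atoms: none
Why: Acid-catalysed solvolysis of the trityl ether through the stabilised trityl cation is far faster than cleavage of the hindered, electron-poor secondary TBS ether, and the γ-lactone is the favoured ring size, so no translactonisation is expected.

Step 6
Reactants: 9 (3R,4S,5R)-3-(tert-butyldimethylsilyloxy)-5-(hydroxymethyl)-4-isopropyldihydrofuran-2(3H)-one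
Product: 10 (2R,3S,4R)-4-(tert-butyldimethylsilyloxy)-3-isopropyl-5-oxotetrahydrofuran-2-carbaldehyde
Conditions: Dess–Martin periodinane, CH2Cl2, 0 °C → rt; used crude
Reagents that add atoms: none
Why: The Dess–Martin oxidation runs without amine base, so the α-acyloxy aldehyde should form without epimerisation at C4, whose trans arrangement is the more stable one in any case.

Step 7
Reactants: 10 (2R,3S,4R)-4-(tert-butyldimethylsilyloxy)-3-isopropyl-5-oxotetrahydrofuran-2-carbaldehyde; 11 carbon tetrabromide
Product: 12 (3R,4S,5R)-3-(tert-butyldimethylsilyloxy)-5-(2,2-dibromovinyl)-4-isopropyldihydrofuran-2(3H)-one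
Conditions: 11 (2 equiv), PPh3 (4 equiv), CH2Cl2, 0 °C; then 10, −20 → 0 °C
Reagents that add atoms: carbon tetrabromide BrC(Br)(Br)Br
Why: The Ramirez dibromo-olefination (first stage of the Corey–Fuchs sequence) is a non-basic Wittig reaction of Ph3P=CBr2 that is fast with an activated aldehyde, turns the formyl carbon into C3 and brings in C2.

Step 8
Reactants: 12 (3R,4S,5R)-3-(tert-butyldimethylsilyloxy)-5-(2,2-dibromovinyl)-4-isopropyldihydrofuran-2(3H)-one; 13 (tributylstannyl)methanol
Product: 14 (3R,4S,5R)-5-[(Z)-2-bromo-3-hydroxyprop-1-enyl]-3-(tert-butyldimethylsilyloxy)-4-isopropyldihydrofuran-2(3H)-one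
Conditions: 13 (1.2 equiv), Pd2(dba)3 (2.5 mol %), P(2-furyl)3 (15 mol %), toluene, 80 °C
Reagents that add atoms: (tributylstannyl)methanol CCCC[Sn](CO)(CCCC)CCCC
Why: In this Stille coupling zerovalent palladium inserts into the less hindered C–Br bond of the 1,1-dibromoalkene, the one trans to C4, and tin transfers its hydroxymethyl group, so C7 enters trans to C4 and the remaining bromine stays cis to it (Z).

Step 9
Reactants: 14 (3R,4S,5R)-5-[(Z)-2-bromo-3-hydroxyprop-1-enyl]-3-(tert-butyldimethylsilyloxy)-4-isopropyldihydrofuran-2(3H)-one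
Product: 15 (3R,4S,5R)-5-[(Z)-2-bromo-3-(2-methoxypropan-2-yloxy)prop-1-enyl]-3-(tert-butyldimethylsilyloxy)-4-isopropyldihydrofuran-2(3H)-one (all-trans)
Conditions: 2-methoxypropene, PPTS (cat.), CH2Cl2, 0 °C; Et3N quench
Reagents that add atoms: 2-methoxypropene COC(C)=C
Why: Acid-catalysed addition of the alcohol to the enol ether (mixed acetal formation) is fast at 0 °C, creates no stereocentre and leaves lactone, TBS ether and vinyl bromide untouched.

Step 10
Reactants: 15 (3R,4S,5R)-5-[(Z)-2-bromo-3-(2-methoxypropan-2-yloxy)prop-1-enyl]-3-(tert-butyldimethylsilyloxy)-4-isopropyldihydrofuran-2(3H)-one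
Product: 19 (4S,5S,6R)-6-(tert-butyldimethylsilyloxy)-4-hydroxy-2-(hydroxymethyl)-5-isopropylcyclohex-2-en-1-one, via alkenyllithium 16 (not isolated), via bridged lithium hemiketal 17 (not isolated), via C7-acetal cyclohexenone 18 (not isolated)
Conditions: t-BuLi (2.1 equiv), THF/Et2O/pentane 4:1:1, 0.01 M, −100 → −78 °C; AcOH, −78 °C; then PPTS, MeOH, 0 °C
Reagents that add atoms: none
Why: t-BuLi exchanges the C2 bromine with retention (its second equivalent destroys t-BuBr), so in 16 lithium stays cis to C4, the descriptor turning to E only because carbon outranks lithium. The carbanion adds to the lactone carbonyl C1 on the ring face that bears the side chain; the new C1–C2 bond closes the carbocycle C1–C6 in 6-exo-trig fashion (5-exo-trig for the transient dihydrofuran ring through O4) and gives the 7-oxabicyclo[2.2.1]hept-2-ene hemiketal 17. Breaking of the strained C1–O4 bond, at the latest on protonation, moves the acyl carbon from oxygen to carbon and releases the enone and the C4–OH of 18 together, which makes the step a Parham-type cyclisation, the intramolecular acylation of an organolithium by an ester after halogen–metal exchange. No lasting stereocentre is created: C4, C5 and C6 are carried over untouched, the exo isopropyl group ending cis and the endo OTBS group trans to O4, while bridgehead C1 of 17 is dictated by the tether and becomes trigonal again. The step needs exchange to outrun attack of t-BuLi on C1 and removal of H6, which −100 °C, high dilution, the shielding C6–OTBS group and the position of H6 on the face opposite to the carbanion should secure. The O7 acetal cannot shift to carbon as a silyl group could, is a poorer leaving group than a silanolate so that allene formation is held back, and falls off in the PPTS/MeOH finish to leave diol 19 with only O6 masked.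

Step 11
Reactants: 19 (4S,5S,6R)-6-(tert-butyldimethylsilyloxy)-4-hydroxy-2-(hydroxymethyl)-5-isopropylcyclohex-2-en-1-one; 20 tigloyl chloride [(E)-2-methylbut-2-enoyl chloride]
Product: 21 (4S,5S,6R)-6-(tert-butyldimethylsilyloxy)-5-isopropyl-4-(tigloyloxy)-2-(tigloyloxymethyl)cyclohex-2-en-1-one
Conditions: 20 (3 equiv), pyridine, DMAP (cat.), CH2Cl2, 0 °C → rt
Reagents that add atoms: tigloyl chloride C/C=C(\C)C(=O)Cl
Why: Nucleophile-catalysed acylation with the acid chloride esterifies the primary O7 and the allylic secondary O4 in one operation, the weak base pyridine avoiding ketene formation and thus deconjugation of the tigloyl group, while O6 stays silylated.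

Step 12
Reactants: 21 (4S,5S,6R)-6-(tert-butyldimethylsilyloxy)-5-isopropyl-4-(tigloyloxy)-2-(tigloyloxymethyl)cyclohex-2-en-1-one
Product: 22 (4S,5R,6R)-6-hydroxy-5-isopropyl-4-(tigloyloxy)-2-(tigloyloxymethyl)cyclohex-2-en-1-one (same spatial arrangement; only the C5 descriptor changes with the priorities)
Conditions: HF·pyridine, pyridine, THF, 0 °C → rt
Reagents that add atoms: none
Why: Fluoride-driven silyl ether cleavage under mildly acidic conditions spares both esters and the enone, avoids base-induced epimerisation at C6, and acyl migration from O4 to O6 is ruled out by their 1,3-trans relation.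

Step 13
Reactants: 22 (4S,5R,6R)-6-hydroxy-5-isopropyl-4-(tigloyloxy)-2-(tigloyloxymethyl)cyclohex-2-en-1-one
Product: 23 (4S,5S,6R)-6-acetoxy-5-isopropyl-4-(tigloyloxy)-2-(tigloyloxymethyl)cyclohex-2-en-1-one (CNP0218511.1)
Conditions: Ac2O, pyridine, CH2Cl2, 0 °C → rt
Reagents that add atoms: acetic anhydride CC(=O)OC(C)=O
Why: Simple acetylation of the only free hydroxyl, an α-ketol, under mild base gives the target, and C6 is not at risk because its 5,6-trans diequatorial arrangement is the stable one.

Compound list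
1 | (R)-5-(hydroxymethyl)furan-2(5H)-one | O=C1O[C@@H](CO)C=C1 | starting material
2 | (R)-5-(trityloxymethyl)furan-2(5H)-one | O=C1O[C@@H](COC(c2ccccc2)(c2ccccc2)c2ccccc2)C=C1 | intermediate
3 | isopropylmagnesium chloride | CC(C)[Mg]Cl | starting material
4 | chloromagnesium enolate of 5 (not isolated) | Cl[Mg]OC1=C[C@@H](C(C)C)[C@H](COC(c2ccccc2)(c2ccccc2)c2ccccc2)O1 | intermediate
5 | (4S,5R)-4-isopropyl-5-(trityloxymethyl)dihydrofuran-2(3H)-one | O=C1O[C@@H](COC(c2ccccc2)(c2ccccc2)c2ccccc2)[C@H](C(C)C)C1 | intermediate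
6 | potassium enolate of 5 (not isolated) | [K]OC1=C[C@@H](C(C)C)[C@H](COC(c2ccccc2)(c2ccccc2)c2ccccc2)O1 | intermediate
7 | (3R,4R,5R)-3-hydroxy-4-isopropyl-5-(trityloxymethyl)dihydrofuran-2(3H)-one | O=C1O[C@@H](COC(c2ccccc2)(c2ccccc2)c2ccccc2)[C@H](C(C)C)[C@H]1O | intermediate
8 | (3R,4S,5R)-3-(tert-butyldimethylsilyloxy)-4-isopropyl-5-(trityloxymethyl)dihydrofuran-2(3H)-one | O=C1O[C@@H](COC(c2ccccc2)(c2ccccc2)c2ccccc2)[C@H](C(C)C)[C@H]1O[Si](C)(C)C(C)(C)C | intermediate
9 | (3R,4S,5R)-3-(tert-butyldimethylsilyloxy)-5-(hydroxymethyl)-4-isopropyldihydrofuran-2(3H)-one | O=C1O[C@@H](CO)[C@H](C(C)C)[C@H]1O[Si](C)(C)C(C)(C)C | intermediate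
10 | (2R,3S,4R)-4-(tert-butyldimethylsilyloxy)-3-isopropyl-5-oxotetrahydrofuran-2-carbaldehyde | O=C1O[C@@H](C=O)[C@H](C(C)C)[C@H]1O[Si](C)(C)C(C)(C)C | intermediate
11 | carbon tetrabromide | BrC(Br)(Br)Br | starting material
12 | (3R,4S,5R)-3-(tert-butyldimethylsilyloxy)-5-(2,2-dibromovinyl)-4-isopropyldihydrofuran-2(3H)-one | O=C1O[C@@H](C=C(Br)Br)[C@H](C(C)C)[C@H]1O[Si](C)(C)C(C)(C)C | intermediate
13 | (tributylstannyl)methanol | CCCC[Sn](CO)(CCCC)CCCC | starting material
14 | (3R,4S,5R)-5-[(Z)-2-bromo-3-hydroxyprop-1-enyl]-3-(tert-butyldimethylsilyloxy)-4-isopropyldihydrofuran-2(3H)-one | O=C1O[C@@H](/C=C(\Br)CO)[C@H](C(C)C)[C@H]1O[Si](C)(C)C(C)(C)C | intermediate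
15 | (3R,4S,5R)-5-[(Z)-2-bromo-3-(2-methoxypropan-2-yloxy)prop-1-enyl]-3-(tert-butyldimethylsilyloxy)-4-isopropyldihydrofuran-2(3H)-one | O=C1O[C@@H](/C=C(\Br)COC(C)(C)OC)[C@H](C(C)C)[C@H]1O[Si](C)(C)C(C)(C)C | intermediate
16 | alkenyllithium: 15 with Li in place of Br, Li cis to C4 (not isolated) | O=C1O[C@@H](/C=C(\[Li])COC(C)(C)OC)[C@H](C(C)C)[C@H]1O[Si](C)(C)C(C)(C)C | intermediate
17 | bridged lithium hemiketal: 7-oxabicyclo[2.2.1]hept-2-ene with OLi on bridgehead C1, CH2O-acetal on C2, exo-isopropyl on C5, endo-OTBS on C6 (not isolated) | [Li]O[C@@]12O[C@@H](C=C1COC(C)(C)OC)[C@H](C(C)C)[C@H]2O[Si](C)(C)C(C)(C)C | intermediate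
18 | (4S,5S,6R)-6-(tert-butyldimethylsilyloxy)-4-hydroxy-5-isopropyl-2-[(2-methoxypropan-2-yloxy)methyl]cyclohex-2-en-1-one (4,5-cis, 5,6-trans; not isolated) | COC(C)(C)OCC1=C[C@H](O)[C@H](C(C)C)[C@@H](O[Si](C)(C)C(C)(C)C)C1=O | intermediate
19 | (4S,5S,6R)-6-(tert-butyldimethylsilyloxy)-4-hydroxy-2-(hydroxymethyl)-5-isopropylcyclohex-2-en-1-one | OCC1=C[C@H](O)[C@H](C(C)C)[C@@H](O[Si](C)(C)C(C)(C)C)C1=O | intermediate
20 | tigloyl chloride, (E)-2-methylbut-2-enoyl chloride | C/C=C(\C)C(=O)Cl | starting material
21 | (4S,5S,6R)-6-(tert-butyldimethylsilyloxy)-5-isopropyl-4-(tigloyloxy)-2-(tigloyloxymethyl)cyclohex-2-en-1-one | C/C=C(\C)C(=O)OCC1=C[C@H](OC(=O)/C(C)=C/C)[C@H](C(C)C)[C@@H](O[Si](C)(C)C(C)(C)C)C1=O | intermediate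
22 | (4S,5R,6R)-6-hydroxy-5-isopropyl-4-(tigloyloxy)-2-(tigloyloxymethyl)cyclohex-2-en-1-one | C/C=C(\C)C(=O)OCC1=C[C@H](OC(=O)/C(C)=C/C)[C@H](C(C)C)[C@@H](O)C1=O | intermediate
23 | (4S,5S,6R)-6-acetoxy-5-isopropyl-4-(tigloyloxy)-2-(tigloyloxymethyl)cyclohex-2-en-1-one | C/C=C(\C)C(=O)OCC1=C[C@H](OC(=O)/C(C)=C/C)[C@H](C(C)C)[C@@H](OC(C)=O)C1=O | target

Total step count: 13. Longest linear sequence: 13 steps (1 → 23).

Steps most likely to fail

Step 10. What may go wrong:
- direct attack of t-BuLi on the lactone carbonyl;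
- proton transfer to the carbanion before it closes;
- a second organolithium addition once the bridge has opened.

Fallback (from 15, back at 19): the strained bicyclic passage is avoided by opening the lactone first. Treatment of 15 with MeNH(OMe)·HCl and 3 in THF at −20 °C should give the hydroxy Weinreb amide F1. Its C4–OH is capped at once with TESCl/imidazole to give the TES ether F2. t-BuLi at −78 °C then closes the same C1–C2 bond on the amide, whose chelated tetrahedral adduct cannot take up a second nucleophile, and gives the fully protected cyclohexenone F3. PPTS in MeOH removes the TES group and the acetal together and delivers 19.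

Step 8. What may go wrong: slow transfer of the sp3 hydroxymethyl group from tin. This would leave time for dehydrobromination, for a second coupling, or for ionisation of the allylic C4–O lactone bond by zerovalent palladium.

Fallback (from 10, back at 14): C2 and C7 are brought in together without palladium or tin. Wittig reaction of 10 with Ph3P=CHCHO in CH2Cl2 should give the (E)-enal F4. Bromine at −78 °C adds to the alkene to give the dibromo aldehyde F5. Et3N in the same flask removes HBr by loss of the acidic H2 and gives the (Z)-2-bromoenal F6, with bromine cis to C4. Luche reduction (NaBH4, CeCl3·7H2O, MeOH, −78 °C) takes the aldehyde only, leaves the lactone and returns 14.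

Step 11. What may go wrong: sluggish acylation of O4 beside the cis isopropyl group. Under forcing conditions this could be joined by conjugate addition–elimination of the nucleophilic catalyst at the newly formed C7 allylic ester, or by deconjugation of the tigloyl unit.

Fallback (from 18, isolated by leaving out the PPTS/MeOH finish of step 10, back at 21): the two esters are installed one after the other, so the hindered one is made before the labile one exists.
- Yamaguchi esterification of 18 (tiglic acid, 2,4,6-trichlorobenzoyl chloride, Et3N, DMAP, toluene) gives the C4 tiglate acetal F7.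
- PPTS in MeOH frees O7 to give the primary alcohol F8.
- 20 in pyridine at 0 °C without DMAP esterifies this unhindered hydroxyl and gives 21.

Further compounds
F1 | step 10 | ring-opened N-methoxy-N-methylamide of the C1 acid with free C4–OH, (Z)-bromoalkene, O7 acetal and O6 TBS as in 15 | CON(C)C(=O)[C@H](O[Si](C)(C)C(C)(C)C)[C@@H](C(C)C)[C@@H](O)/C=C(\Br)COC(C)(C)OC
F2 | step 10 | C4 triethylsilyl ether of F1 | CON(C)C(=O)[C@H](O[Si](C)(C)C(C)(C)C)[C@@H](C(C)C)[C@@H](O[Si](CC)(CC)CC)/C=C(\Br)COC(C)(C)OC
F3 | step 10 | C4 triethylsilyl ether of 18 | COC(C)(C)OCC1=C[C@H](O[Si](CC)(CC)CC)[C@H](C(C)C)[C@@H](O[Si](C)(C)C(C)(C)C)C1=O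
F4 | step 8 | (E)-3-[(2S,3S,4R)-4-(tert-butyldimethylsilyloxy)-3-isopropyl-5-oxotetrahydrofuran-2-yl]acrylaldehyde | O=C1O[C@@H](/C=C/C=O)[C@H](C(C)C)[C@H]1O[Si](C)(C)C(C)(C)C
F5 | step 8 | 2,3-dibromo aldehyde from anti addition of bromine to F4 (both C–Br epimer pairs converge on F6) | O=C1O[C@@H](C(Br)C(Br)C=O)[C@H](C(C)C)[C@H]1O[Si](C)(C)C(C)(C)C
F6 | step 8 | (Z)-2-bromo analogue of F4, bromine cis to C4 | O=C1O[C@@H](/C=C(\Br)C=O)[C@H](C(C)C)[C@H]1O[Si](C)(C)C(C)(C)C
F7 | step 11 | C4 tiglate of 18 | COC(C)(C)OCC1=C[C@H](OC(=O)/C(C)=C/C)[C@H](C(C)C)[C@@H](O[Si](C)(C)C(C)(C)C)C1=O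
F8 | step 11 | C4 tiglate of 19 with free C7–OH | OCC1=C[C@H](OC(=O)/C(C)=C/C)[C@H](C(C)C)[C@@H](O[Si](C)(C)C(C)(C)C)C1=O
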